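**Plan**

- Retrosynthesis: after removal of the acid-labile groups, the cinnamate C=C is cut back to a C4 aldehyde. Then three bonds are cut at once: C2–aryl, C3–C(=O) and the acyl C–O bond to the shikimate C5 oxygen. This leaves a 2,3-unsubstituted benzofuran, an aryl iodide, CO and a shikimate alcohol.
- Forward: ring A is made as a benzofuran (Sonogashira coupling, then 5-endo closure of the furan ring). Aryl iodide and shikimate alcohol are made separately. The three pieces and CO are joined in one step, with no ring formed. Acetal hydrolysis, Wittig olefination and one acidic deprotection finish the route.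
- Enabling feature: on the dihydrofuran ring the C2 aryl group and the C3 ester carbonyl are cis. That is the pattern left by adding an aryl group and a carbonyl to the same face of the C2=C3 bond of a benzofuran. Palladium at benzylic C3 has no syn β-hydrogen, so it can be carbonylated.
- Stereochemistry: C3, C4 and C5 of the cyclohexene come unchanged from shikimic acid. C2 of the dihydrobenzofuran is set by the chiral bisphosphine in the carbopalladation. C3 follows from syn insertion and retentive CO insertion. The E alkene comes from a stabilised ylide.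

Key step: step 10

Assumption: the facial sense of (S)-BINAP on the benzofuran is taken by analogy with the arylation of 2,3-dihydrofuran. If it proves opposite, (R)-BINAP is used and nothing else changes. Numbering: benzofuran O1, C2, C3, C3a, C4–C7, C7a; shikimate C1 (carboxyl) to C6.

**Route**

Step 1
Reactants: 1 3,4-dihydroxybenzaldehyde
Product: 2 3-hydroxy-4-(methoxymethoxy)benzaldehyde
Conditions: MOMCl (1.05 equiv), K2CO3 (1.1 equiv), acetone, 0 °C to rt
Reagents that add atoms: chloromethyl methyl ether, COCCl
Why: Williamson-type O-alkylation in which the 4-hydroxyl, para to the formyl group, is the more acidic phenol and is the one deprotonated by one equivalent of carbonate, so the MOM group should go there selectively.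

Step 2
Reactants: 2 3-hydroxy-4-(methoxymethoxy)benzaldehyde
Product: 3 3-hydroxy-2-iodo-4-(methoxymethoxy)benzaldehyde
Conditions: ICl, pyridine, 1,4-dioxane, 0 °C to rt
Reagents that add atoms: iodine monochloride, ICl
Why: Electrophilic aromatic iodination ortho to the free phenol, at the position between hydroxyl and formyl that isovanillin-type substrates take under these conditions, with pyridine keeping the medium non-acidic for the MOM ether.

Step 3
Reactants: 3 3-hydroxy-2-iodo-4-(methoxymethoxy)benzaldehyde
Product: 4 3-hydroxy-4-(methoxymethoxy)-2-[(trimethylsilyl)ethynyl]benzaldehyde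
Conditions: HC≡CSiMe3, Pd(PPh3)2Cl2 (cat.), CuI (cat.), Et3N, THF, rt
Reagents that add atoms: trimethylsilylacetylene, C#C[Si](C)(C)C
Why: Sonogashira coupling of an aryl iodide proceeds at room temperature beside a free ortho hydroxyl and a formyl group, and any silylbenzofuran formed by early cyclisation would converge in step 4.

Step 4
Reactants: 4 3-hydroxy-4-(methoxymethoxy)-2-[(trimethylsilyl)ethynyl]benzaldehyde
Product: 6 7-(methoxymethoxy)-1-benzofuran-4-carbaldehyde, via terminal alkyne phenol 5 (not isolated)
Conditions: Bu4NF·3H2O, THF, 65 °C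
Reagents that add atoms: none
Why: Fluoride removes the silyl group and the phenoxide then adds to the terminal alkyne carbon in a 5-endo-dig cycloisomerisation, the usual fluoride-mediated benzofuran synthesis from ortho-alkynylphenols.

Step 5
Reactants: 6 7-(methoxymethoxy)-1-benzofuran-4-carbaldehyde
Product: 7 4-(1,3-dioxolan-2-yl)-7-(methoxymethoxy)-1-benzofuran
Conditions: (Me3SiOCH2)2, Me3SiOTf (cat.), CH2Cl2, −78 to −20 °C; pyridine quench
Reagents that add atoms: 1,2-bis(trimethylsilyloxy)ethane, C[Si](C)(C)OCCO[Si](C)(C)C
Why: Noyori acetalisation under aprotic conditions at low temperature turns the aryl aldehyde into the dioxolane without the protic acid and free diol that would endanger the MOM ether.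

Step 6
Reactants: 8 catechol
Product: 9 1,2-bis(methoxymethoxy)benzene
Conditions: NaH, MOMCl, DMF, 0 °C to rt
Reagents that add atoms: chloromethyl methyl ether, COCCl
Why: Double Williamson etherification of the catechol dianion with the reactive α-chloro ether.

Step 7
Reactants: 9 1,2-bis(methoxymethoxy)benzene
Product: 10 4-iodo-1,2-bis(methoxymethoxy)benzene
Conditions: NIS, CF3CO2H (10 mol %), MeCN, 0 °C to rt
Reagents that add atoms: N-iodosuccinimide, O=C1CCC(=O)N1I
Why: Electrophilic aromatic iodination para to one of the two equivalent alkoxy groups, with only catalytic acid to activate NIS so that the MOM ethers should survive.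

Step 8
Reactants: 11 shikimic acid
Product: 12 3,4-O-isopropylideneshikimic acid
Conditions: Me2C(OMe)2, TsOH·H2O (cat.), acetone, rt
Reagents that add atoms: 2,2-dimethoxypropane, COC(C)(C)OC
Why: Acid-catalysed transketalisation in which the cis-3,4-diol forms the five-membered acetonide in preference to the trans-4,5-diol, leaving the C5 hydroxyl free and touching no stereocentre.

Step 9
Reactants: 12 3,4-O-isopropylideneshikimic acid
Product: 13 tert-butyl 3,4-O-isopropylideneshikimate (free C5 hydroxyl)
Conditions: Me2NCH(OtBu)2, toluene, 80 °C
Reagents that add atoms: N,N-dimethylformamide di-tert-butyl acetal, CN(C)C(OC(C)(C)C)OC(C)(C)C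
Why: Neutral tert-butyl esterification by O-alkylation of the carboxylate within the ion pair formed from the amide acetal, which leaves the secondary hydroxyl and the acetonide alone.

Step 10
Reactants: 7 4-(1,3-dioxolan-2-yl)-7-(methoxymethoxy)-1-benzofuran (1.5 equiv); 10 4-iodo-1,2-bis(methoxymethoxy)benzene; 13 tert-butyl 3,4-O-isopropylideneshikimate
Product: 14 tert-butyl 3,4-O-isopropylideneshikimat-5-yl (2S,3R)-2-[3,4-bis(methoxymethoxy)phenyl]-4-(1,3-dioxolan-2-yl)-7-(methoxymethoxy)-2,3-dihydro-1-benzofuran-3-carboxylate (C2 aryl and C3 ester cis)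
Conditions: Pd(OAc)2 (10 mol %), (S)-BINAP (12 mol %), Ag2CO3 (1 equiv), 4 Å MS, CO (1 atm), 1,4-dioxane, 60 °C
Reagents that add atoms: carbon monoxide, [C-]#[O+]
Why: Proposed new method: oxidative addition of 10 to zerovalent palladium and iodide abstraction by silver should give a cationic BINAP arylpalladium species that adds syn across the enol-ether-like C2=C3 bond of 7 with aryl at the oxygen-bearing C2 and palladium at benzylic C3, after which CO insertion with retention and alcoholysis of the acylpalladium by the C5 hydroxyl of 13 release 14 and zerovalent palladium. The closest known reaction types are the enantioselective Heck arylation of 2,3-dihydrofuran, the arylcarbonylation of norbornene-type alkenes that lack a syn β-hydrogen, and the intramolecular dearomative carbopalladation–carbonylation of indoles and benzofurans; the intermolecular three-component version on a benzofuran is the untested part. No ring closes, since the furan ring of 7 is kept and only loses its aromaticity. C2 is set by the enantiofacial choice of the BINAP-bound palladium in the carbopalladation, and C3 follows from it because syn insertion puts palladium cis to the aryl group and CO insertion retains configuration, giving the (2S,3R) cis ester. The step needs C2 regioselectivity, secured by the polarisation of the O1–C2=C3 enol ether and benzylic stabilisation of palladium at C3, and carbonylation faster than loss of palladium, secured by the only β-hydrogen (on C2) being anti to the metal. Premature carbonylation of the arylpalladium is held back by the low CO pressure and the excess of 7, and because 13 is enantiopure any product from the minor face is a diastereomer removable by chromatography.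

Step 11
Reactants: 14 the dioxolane-bearing cis ester
Product: 15 tert-butyl 3,4-O-isopropylideneshikimat-5-yl (2S,3R)-2-[3,4-bis(methoxymethoxy)phenyl]-4-formyl-7-(methoxymethoxy)-2,3-dihydro-1-benzofuran-3-carboxylate
Conditions: PPTS (cat.), acetone–H2O (20:1), rt to 40 °C
Reagents that add atoms: water, O
Why: Acid-catalysed acetal hydrolysis in which the benzylic oxocarbenium ion from the aryl dioxolane, stabilised by the para MOM-oxy group, forms far more readily than cations from the formaldehyde acetals or from the acetonide, whose exchange with acetone is degenerate.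

Step 12
Reactants: 15 the C4 aldehyde
Product: 16 tert-butyl 3,4-O-isopropylideneshikimat-5-yl (2S,3R)-2-[3,4-bis(methoxymethoxy)phenyl]-4-[(E)-3-tert-butoxy-3-oxoprop-1-enyl]-7-(methoxymethoxy)-2,3-dihydro-1-benzofuran-3-carboxylate
Conditions: Ph3P=CHCO2tBu, toluene, rt to 50 °C
Reagents that add atoms: tert-butyl (triphenylphosphoranylidene)acetate, CC(C)(C)OC(=O)C=P(c1ccccc1)(c1ccccc1)c1ccccc1
Why: Wittig olefination with a stabilised ylide gives the E-cinnamate and the ylide is too weakly basic to deprotonate C3, so the cis ester should survive.

Step 13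
Reactants: 16 the fully protected cinnamate
Product: 17 CNP0312618.1, (E)-3-[(2S,3R)-2-(3,4-dihydroxyphenyl)-7-hydroxy-3-(shikim-5-O-ylcarbonyl)-2,3-dihydro-1-benzofuran-4-yl]prop-2-enoic acid
Conditions: CF3CO2H–H2O (9:1), 0 °C to rt; reversed-phase chromatography
Reagents that add atoms: none
Why: Acid-mediated global deprotection in which aqueous trifluoroacetic acid hydrolyses the three MOM acetals and the acetonide and cleaves both tert-butyl esters through the tert-butyl cation, while the secondary alkyl ester on the shikimate C5 oxygen is stable to acid at this temperature.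

**Compound list**

1 | 3,4-dihydroxybenzaldehyde | O=Cc1ccc(O)c(O)c1 | starting material
2 | 3-hydroxy-4-(methoxymethoxy)benzaldehyde | O=Cc1ccc(OCOC)c(O)c1 | intermediate
3 | 3-hydroxy-2-iodo-4-(methoxymethoxy)benzaldehyde | O=Cc1ccc(OCOC)c(O)c1I | intermediate
4 | 3-hydroxy-4-(methoxymethoxy)-2-[(trimethylsilyl)ethynyl]benzaldehyde | O=Cc1ccc(OCOC)c(O)c1C#C[Si](C)(C)C | intermediate
5 | 2-ethynyl-3-hydroxy-4-(methoxymethoxy)benzaldehyde (formed in the flask, not isolated) | O=Cc1ccc(OCOC)c(O)c1C#C | intermediate
6 | 7-(methoxymethoxy)-1-benzofuran-4-carbaldehyde | O=Cc1ccc(OCOC)c2occc12 | intermediate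
7 | 4-(1,3-dioxolan-2-yl)-7-(methoxymethoxy)-1-benzofuran | COCOc1ccc(C2OCCO2)c2ccoc12 | intermediate
8 | catechol | Oc1ccccc1O | starting material
9 | 1,2-bis(methoxymethoxy)benzene | COCOc1ccccc1OCOC | intermediate
10 | 4-iodo-1,2-bis(methoxymethoxy)benzene | COCOc1ccc(I)cc1OCOC | intermediate
11 | shikimic acid, (3R,4S,5R) | O[C@@H]1CC(C(=O)O)=C[C@@H](O)[C@H]1O | starting material
12 | 3,4-O-isopropylideneshikimic acid, (3R,4S,5R) | O[C@@H]1CC(C(=O)O)=C[C@@H](O2)[C@H]1OC2(C)C | intermediate
13 | tert-butyl 3,4-O-isopropylideneshikimate, (3R,4S,5R), free C5 hydroxyl | O[C@@H]1CC(C(=O)OC(C)(C)C)=C[C@@H](O2)[C@H]1OC2(C)C | intermediate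
14 | cis-(2S,3R)-2-aryl-2,3-dihydrobenzofuran-3-carboxylic shikimate ester with C4 dioxolane, three MOM ethers, acetonide and tert-butyl ester | O1CCOC1c1ccc(OCOC)c2c1[C@@H](C(=O)O[C@@H]1CC(C(=O)OC(C)(C)C)=C[C@@H](O3)[C@H]1OC3(C)C)[C@@H](c1ccc(OCOC)c(OCOC)c1)O2 | intermediate
15 | C4 aldehyde corresponding to 14, (2S,3R) | O=Cc1ccc(OCOC)c2c1[C@@H](C(=O)O[C@@H]1CC(C(=O)OC(C)(C)C)=C[C@@H](O3)[C@H]1OC3(C)C)[C@@H](c1ccc(OCOC)c(OCOC)c1)O2 | intermediate
16 | (E)-tert-butyl cinnamate corresponding to 15, (2S,3R) | CC(C)(C)OC(=O)/C=C/c1ccc(OCOC)c2c1[C@@H](C(=O)O[C@@H]1CC(C(=O)OC(C)(C)C)=C[C@@H](O3)[C@H]1OC3(C)C)[C@@H](c1ccc(OCOC)c(OCOC)c1)O2 | intermediate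
17 | CNP0312618.1 | O=C(O)/C=C/c1ccc(O)c2c1[C@@H](C(=O)O[C@@H]1CC(C(=O)O)=C[C@@H](O)[C@H]1O)[C@@H](c1ccc(O)c(O)c1)O2 | target

**Count**

Total steps: 13. Longest linear sequence: 9 steps (steps 1–5, then 10–13).

**Steps most likely to fail**

Step 10. Several processes can take over:
- CO may insert into the arylpalladium before it meets the benzofuran, giving direct esterification of the aryl iodide by 13.
- The benzylpalladium may lose palladium and rearomatise to a 2-arylbenzofuran.
- Alcoholysis by the hindered alcohol may be slow.
- Facial selectivity may be poor.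

The fallback uses known carbene chemistry; it sets out from 3 (with 10 and 13) and returns at 14.
- Iodine–magnesium exchange on 10 (iPrMgCl·LiCl, THF) and addition to paraformaldehyde would give 3,4-bis(methoxymethoxy)benzyl alcohol F1.
- Mitsunobu etherification of 3 with F1 (PPh3, DIAD) would give 3-{[3,4-bis(methoxymethoxy)phenyl]methoxy}-2-iodo-4-(methoxymethoxy)benzaldehyde F2.
- Acetalisation as in step 5 would give the corresponding aryl dioxolane F3.
- Separately, 13 would be acylated with bromoacetyl bromide and pyridine to the shikimate bromoacetate F4, then converted with N,N'-ditosylhydrazine and DBU into the shikimate diazoacetate F5.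
- Palladium-catalysed coupling of the aryl iodide with the diazo ester, keeping the diazo group (Pd(PPh3)4, Ag2CO3, Et3N, toluene, rt), would give the aryldiazoacetate F6.
- Rh2(PTTL)4 (catalyst enantiomer giving the 2S,3R ester) in toluene at −60 °C would then insert the carbene into the benzylic C–H bond of the ether. This closes the dihydrofuran ring through the C2–C3 bond with the cis selectivity known for this catalyst class, giving 14.
- The low temperature is chosen so that reversible ylide formation at the acetal oxygen should have no productive exit. The enantiopure ester again turns any wrong-face product into a separable diastereomer.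

Step 13. Acid may ionise the benzylic C2–O bond next to the electron-rich aryl group and erode the cis relationship. The acyl group may migrate from O5 to O4. Released formaldehyde or tert-butyl cation may alkylate the catechol rings.

The fallback sets out from 16 and returns at 17. It replaces the single protic solvolysis by two stages.
- Silyl transfer (Me3SiOTf, 2,2'-bipyridyl, CH2Cl2, 0 °C, then water) would cleave the MOM ethers and tert-butyl esters through silyl ethers and silyl esters. This would give the acetonide-retaining pentahydroxy... more exactly the triphenol diacid acetonide F7.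
- The acetonide of F7 would then be released under much milder hydrolysis (sulfonic acid resin in aqueous acetonitrile, rt) to give 17.

Step 12. The ylide may act as a base and cause epimerisation at C3 or E1cB opening of the dihydrofuran ring. The hindered aldehyde may also react slowly enough to require heating.

The fallback sets out from 15 and returns at 16.
- Non-basic Takai methylenation (CH2I2, Zn, Ti(OiPr)4, THF) would give the 4-vinyl compound F8.
- Cross-metathesis of F8 with tert-butyl acrylate (second-generation Hoveyda–Grubbs catalyst, CH2Cl2, 40 °C) would give the E-cinnamate 16. The trisubstituted, conjugated shikimate alkene should not take part.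

**Further compounds**

F1 | step 10 | 3,4-bis(methoxymethoxy)benzyl alcohol | OCc1ccc(OCOC)c(OCOC)c1
F2 | step 10 | 3-{[3,4-bis(methoxymethoxy)phenyl]methoxy}-2-iodo-4-(methoxymethoxy)benzaldehyde | O=Cc1ccc(OCOC)c(OCc2ccc(OCOC)c(OCOC)c2)c1I
F3 | step 10 | 2-{3-{[3,4-bis(methoxymethoxy)phenyl]methoxy}-2-iodo-4-(methoxymethoxy)phenyl}-1,3-dioxolane | COCOc1ccc(C2OCCO2)c(I)c1OCc1ccc(OCOC)c(OCOC)c1
F4 | step 10 | tert-butyl 5-O-(bromoacetyl)-3,4-O-isopropylideneshikimate | O=C(CBr)O[C@@H]1CC(C(=O)OC(C)(C)C)=C[C@@H](O2)[C@H]1OC2(C)C
F5 | step 10 | tert-butyl 5-O-(diazoacetyl)-3,4-O-isopropylideneshikimate | [N-]=[N+]=CC(=O)O[C@@H]1CC(C(=O)OC(C)(C)C)=C[C@@H](O2)[C@H]1OC2(C)C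
F6 | step 10 | tert-butyl 3,4-O-isopropylideneshikimat-5-yl 2-diazo-2-{2-{[3,4-bis(methoxymethoxy)phenyl]methoxy}-6-(1,3-dioxolan-2-yl)-3-(methoxymethoxy)phenyl}acetate | COCOc1ccc(C2OCCO2)c(C(=[N+]=[N-])C(=O)O[C@@H]2CC(C(=O)OC(C)(C)C)=C[C@@H](O3)[C@H]2OC3(C)C)c1OCc1ccc(OCOC)c(OCOC)c1
F7 | step 13 | 3,4-O-isopropylidene derivative of 17 (free phenols and free carboxylic acids) | O=C(O)/C=C/c1ccc(O)c2c1[C@@H](C(=O)O[C@@H]1CC(C(=O)O)=C[C@@H](O3)[C@H]1OC3(C)C)[C@@H](c1ccc(O)c(O)c1)O2
F8 | step 12 | 4-vinyl analogue of 15 | C=Cc1ccc(OCOC)c2c1[C@@H](C(=O)O[C@@H]1CC(C(=O)OC(C)(C)C)=C[C@@H](O3)[C@H]1OC3(C)C)[C@@H](c1ccc(OCOC)c(OCOC)c1)O2
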